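**Plan**

- Retrosynthesis: the O7–S bond and the 4'-O–benzyl bond are cut first. Ring A is then opened at C4a–C5, C5–C6 and C7–C8, giving a C6–C7 ynol ether (O7 as silyl ether) and a 6-aryl-4-pyranone with a diazoacetyl group (future C8 and C5) on the future C8a.
- Enabling feature: ring A (C4a, C5, C6, C7, C8, C8a) is a resorcinol fused to ring C through C4a=C8a, with oxygen on C5 (peri to C4=O) and on C7. A vinylketene/ynol ether benzannulation delivers exactly this 1,3-dioxygenated arene, with the two oxygens already differentiated.
- Forward order: ring B arrives with the acetophenone. Ring C is built by two Claisen condensations and cyclodehydration, and the pyranone acid is converted into the diazo ketone. Ring A closes last by photo-Wolff rearrangement, [2+2] addition of (triisopropylsilyloxy)acetylene, 4π opening and 6π closure.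
- End game: fluoride frees only O7, which is sulfated while O5 is chelated and O4' is benzylated; hydrogenolysis and protonation finish the route.
- Stereochemistry: the target has no stereocentre, stereogenic axis or configured double bond, so nothing has to be set or preserved.

Key step: step 6

Remark on the chemistry: the target is achiral, so "single enantiomer" asks only for the constitution. Aryl hydrogen sulfates are fragile as free acids, so the sulfate is carried as its sodium salt and protonated only in the last operation.

**Route**

Step 1
Reactants: 1 4'-(benzyloxy)acetophenone; 2 ethyl acetate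
Product: 3 1-[4-(benzyloxy)phenyl]butane-1,3-dione
Conditions: NaH (2.2 equiv), 2 (3 equiv), THF, reflux; aq. HCl
Reagents that add atoms: none
Why: Crossed Claisen condensation of the methyl ketone enolate with ethyl acetate should be driven to completion by deprotonation of the β-diketone formed, and the benzyl ether is inert to NaH.

Step 2
Reactants: 3 1-[4-(benzyloxy)phenyl]butane-1,3-dione; 4 diethyl oxalate
Product: 6 ethyl 6-[4-(benzyloxy)phenyl]-4-oxo-4H-pyran-2-carboxylate, via triketo ester 5 (not isolated)
Conditions: NaOEt (2.5 equiv), EtOH, 0 → 50 °C; then conc. HCl (to pH 1), EtOH, 70 °C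
Reagents that add atoms: none
Why: Claisen condensation with diethyl oxalate should settle on the terminal methyl group (acylation at the central carbon is reversible, and the terminal product is held as a stable dianion), and acid-catalysed cyclodehydration of the 1,3,5-tricarbonyl unit then gives the 4-pyranone as in the chelidonic acid synthesis.

Step 3
Reactants: 6 ethyl 6-[4-(benzyloxy)phenyl]-4-oxo-4H-pyran-2-carboxylate
Product: 7 6-[4-(benzyloxy)phenyl]-4-oxo-4H-pyran-2-carboxylic acid
Conditions: LiOH·H2O (1.3 equiv), THF–H2O, 0 °C; then 1 M HCl to pH 2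
Reagents that add atoms: lithium hydroxide, [Li+].[OH-]
Why: Saponification of an ester activated by the adjacent ring oxygen should be fast at 0 °C, and any ring-opened triketo acid formed by hydroxide addition recloses to the pyranone on acidification.

Step 4
Reactants: 7 6-[4-(benzyloxy)phenyl]-4-oxo-4H-pyran-2-carboxylic acid
Product: 9 2-[4-(benzyloxy)phenyl]-6-(2-diazoacetyl)-4H-pyran-4-one, via acid chloride 8 (not isolated)
Conditions: (COCl)2, DMF (cat.), CH2Cl2, 0 °C → rt, evaporate; CH2N2 (3 equiv), Et2O–THF, 0 °C, dark
Reagents that add atoms: diazomethane, C=[N+]=[N-]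
Why: Acid chloride formation under Vilsmeier catalysis followed by C-acylation of diazomethane (the first stage of an Arndt–Eistert sequence) should give the diazo ketone, with a second equivalent of diazomethane removing HCl as chloromethane.

Step 5
Reactants: 10 acetylene; 11 triisopropylsilyl trifluoromethanesulfonate
Product: 14 (triisopropylsilyloxy)acetylene, via lithium acetylide 12 (not isolated), via lithium ethynolate 13 (not isolated)
Conditions: 10 (excess), LiHMDS (2.0 equiv), THF, −78 °C; t-BuOOH (1.0 equiv, decane), −78 → 0 °C; Ar purge; 11 (1.05 equiv), −78 → 0 °C; pentane, cold H2O wash; distil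
Reagents that add atoms: tert-butyl hydroperoxide, CC(C)(C)OO
Why: Oxidation of a lithium acetylide by lithium tert-butyl peroxide (attack of the acetylide carbon on the O–O bond) should give the ynolate while excess acetylene suppresses disproportionation of the monolithium acetylide, and the bulky silyl triflate silylates the ynolate on oxygen rather than on carbon.

Step 6
Reactants: 9 2-[4-(benzyloxy)phenyl]-6-(2-diazoacetyl)-4H-pyran-4-one; 14 (triisopropylsilyloxy)acetylene
Product: 19 4'-(benzyloxy)-5-hydroxy-7-(triisopropylsilyloxy)flavone, via pyranonylketene 15 (not isolated), via silyloxycyclobutenone 16 (not isolated), via dienylketene 17 (not isolated), via 4aH-chromene-4,5-dione 18 (not isolated)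
Conditions: 14 (2 equiv), hν (420 nm LEDs), degassed ClCH2CH2Cl, rt; then 80 °C
Reagents that add atoms: none
Why: Light of 420 nm should be absorbed by the diazo ketone band only, so 9 loses N2 and undergoes Wolff rearrangement to pyranonylketene 15, a vinylketene whose alkene is the pyranone C5=C6 bond (future C4a=C8a). The electron-rich alkyne 14 adds to the ketene C=C in a [2+2] cycloaddition that forms C5–C6 and C7–C8 and gives cyclobutenone 16; on warming, 16 opens by 4π electrocyclic cleavage of its C5–C8 bond to dienylketene 17. Ring A then closes by thermal disrotatory 6π electrocyclisation to a six-membered carbocycle, the electrophilic ketene carbon C5 bonding to the enol-ether-like pyranone carbon C4a, and enolisation of dienone 18 restores the pyranone and leaves the C5 hydroxyl hydrogen-bonded to C4=O. The closest known reaction is the Danheiser benzannulation in its photochemical diazo ketone form, established for alkenyl, aryl and heteroaryl diazomethyl ketones with silyloxyalkynes, and a pyranone double bond is less aromatic than the benzene and furan bonds that already take part. No stereocentre is created, the sp3 carbons of 16 and 18 being transient. The selectivity needed is regiochemical (silyloxy carbon at C7, not C6) and is secured by the polarisation of 14, whose unsubstituted nucleophilic carbon attacks the ketene carbonyl carbon, while closure can only occur at C4a because the other neighbour of C8a is the ring oxygen.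

Step 7
Reactants: 19 4'-(benzyloxy)-5-hydroxy-7-(triisopropylsilyloxy)flavone
Product: 20 4'-(benzyloxy)-5,7-dihydroxyflavone
Conditions: TBAF (1.1 equiv), AcOH (1.2 equiv), THF, 0 °C
Reagents that add atoms: none
Why: Fluoride-mediated cleavage of the phenolic Si–O bond should be fast at 0 °C, and acetic acid buffers the phenoxide so that the benzyl ether and the pyranone are untouched.

Step 8
Reactants: 20 4'-(benzyloxy)-5,7-dihydroxyflavone
Product: 21 sodium 4'-(benzyloxy)-5-hydroxyflavon-7-yl sulfate
Conditions: SO3·pyridine (2.5 equiv), pyridine, rt; aq. NaHCO3; C18 or Sephadex LH-20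
Reagents that add atoms: sulfur trioxide–pyridine complex, [O-]S(=O)(=O)[n+]1ccccc1; sodium hydrogen carbonate, [Na+].OC([O-])=O
Why: O-Sulfation of a phenol with the SO3–pyridine complex should occur only at O7, because the C5 hydroxyl is held in the hydrogen bond to C4=O and O4' is benzylated, and bicarbonate exchanges pyridinium for sodium.

Step 9
Reactants: 21 sodium 4'-(benzyloxy)-5-hydroxyflavon-7-yl sulfate
Product: 23 apigenin 7-sulfate (5-hydroxy-2-(4-hydroxyphenyl)-4-oxo-4H-chromen-7-yl hydrogen sulfate), via sodium apigenin 7-sulfate 22 (not isolated)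
Conditions: H2 (1 atm), 10% Pd/C, MeOH–H2O, rt; filter; 1 M HCl (1.0 equiv), 0 °C; C18 desalting, lyophilise
Reagents that add atoms: none
Why: Hydrogenolysis of the benzyl aryl ether over Pd/C at 1 atm under neutral conditions should leave the sulfate monoester anion and the flavone C2=C3 bond intact, and brief cold protonation of the sodium salt gives the acid form.

**Compound list**

1 | 4'-(benzyloxy)acetophenone | CC(=O)c1ccc(OCc2ccccc2)cc1 | starting material
2 | ethyl acetate | CCOC(C)=O | starting material
3 | 1-[4-(benzyloxy)phenyl]butane-1,3-dione | CC(=O)CC(=O)c1ccc(OCc2ccccc2)cc1 | intermediate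
4 | diethyl oxalate | CCOC(=O)C(=O)OCC | starting material
5 | ethyl 6-[4-(benzyloxy)phenyl]-2,4,6-trioxohexanoate (triketo ester, formed as its sodium enolate) | CCOC(=O)C(=O)CC(=O)CC(=O)c1ccc(OCc2ccccc2)cc1 | intermediate
6 | ethyl 6-[4-(benzyloxy)phenyl]-4-oxo-4H-pyran-2-carboxylate | CCOC(=O)c1cc(=O)cc(-c2ccc(OCc3ccccc3)cc2)o1 | intermediate
7 | 6-[4-(benzyloxy)phenyl]-4-oxo-4H-pyran-2-carboxylic acid | OC(=O)c1cc(=O)cc(-c2ccc(OCc3ccccc3)cc2)o1 | intermediate
8 | 6-[4-(benzyloxy)phenyl]-4-oxo-4H-pyran-2-carbonyl chloride | ClC(=O)c1cc(=O)cc(-c2ccc(OCc3ccccc3)cc2)o1 | intermediate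
9 | 2-[4-(benzyloxy)phenyl]-6-(2-diazoacetyl)-4H-pyran-4-one | [N-]=[N+]=CC(=O)c1cc(=O)cc(-c2ccc(OCc3ccccc3)cc2)o1 | intermediate
10 | acetylene | C#C | starting material
11 | triisopropylsilyl trifluoromethanesulfonate | CC(C)[Si](OS(=O)(=O)C(F)(F)F)(C(C)C)C(C)C | starting material
12 | lithium acetylide | [Li+].[C-]#C | intermediate
13 | lithium ethynolate | [Li+].[O-]C#C | intermediate
14 | (triisopropylsilyloxy)acetylene | C#CO[Si](C(C)C)(C(C)C)C(C)C | intermediate
15 | 2-[4-(benzyloxy)phenyl]-6-(2-oxoethenyl)-4H-pyran-4-one (pyranonylketene) | O=C=Cc1cc(=O)cc(-c2ccc(OCc3ccccc3)cc2)o1 | intermediate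
16 | 2-[4-(benzyloxy)phenyl]-6-[4-oxo-2-(triisopropylsilyloxy)cyclobut-2-en-1-yl]-4H-pyran-4-one (racemic, transient) | O=C1C=C(O[Si](C(C)C)(C(C)C)C(C)C)C1c1cc(=O)cc(-c2ccc(OCc3ccccc3)cc2)o1 | intermediate
17 | 2-[4-(benzyloxy)phenyl]-6-[4-oxo-2-(triisopropylsilyloxy)buta-1,3-dien-1-yl]-4H-pyran-4-one (ketene arm and pyranone cis on the C1=C2 bond) | O=C=C/C(O[Si](C(C)C)(C(C)C)C(C)C)=C\c1cc(=O)cc(-c2ccc(OCc3ccccc3)cc2)o1 | intermediate
18 | 2-[4-(benzyloxy)phenyl]-7-(triisopropylsilyloxy)-4aH-chromene-4,5-dione (racemic, transient) | O=C1C=C(O[Si](C(C)C)(C(C)C)C(C)C)C=C2OC(-c3ccc(OCc4ccccc4)cc3)=CC(=O)C12 | intermediate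
19 | 4'-(benzyloxy)-5-hydroxy-7-(triisopropylsilyloxy)flavone | O=c1cc(-c2ccc(OCc3ccccc3)cc2)oc2cc(O[Si](C(C)C)(C(C)C)C(C)C)cc(O)c12 | intermediate
20 | 4'-(benzyloxy)-5,7-dihydroxyflavone | O=c1cc(-c2ccc(OCc3ccccc3)cc2)oc2cc(O)cc(O)c12 | intermediate
21 | sodium 4'-(benzyloxy)-5-hydroxyflavon-7-yl sulfate | [Na+].O=c1cc(-c2ccc(OCc3ccccc3)cc2)oc2cc(OS(=O)(=O)[O-])cc(O)c12 | intermediate
22 | sodium apigenin 7-sulfate | [Na+].O=c1cc(-c2ccc(O)cc2)oc2cc(OS(=O)(=O)[O-])cc(O)c12 | intermediate
23 | apigenin 7-sulfate | O=c1cc(-c2ccc(O)cc2)oc2cc(OS(=O)(=O)O)cc(O)c12 | target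

**Step count**

Total: 9 steps. Longest linear sequence: 8 steps (steps 1–4 and 6–9); step 5 is a one-step branch.

**Steps most likely to fail**

Step 6. The ketene may be consumed by dimerisation or by photodecomposition of the pyranone chromophore before it meets the alkyne, or the sequence may stall at the cyclobutenone because the 6π closure onto the pyranone bond is slow. The fallback takes ring A from phloroglucinol instead. It sets out from 1, which is C-acylated with diethyl carbonate (NaH, THF) to give ethyl 3-[4-(benzyloxy)phenyl]-3-oxopropanoate F1. F1 is then heated with phloroglucinol without solvent or catalyst at about 240 °C (or under microwave heating) in a Mentzer-type chromone condensation. This should give the 5,7-dihydroxyflavone directly, and the route is rejoined at 20.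

Step 5. The monolithium acetylide may disproportionate to insoluble dilithium acetylide before it is oxidised, the ynolate may be silylated on carbon, or the volatile ynol ether may be lost on isolation. The fallback replaces the silyl ynol ether by an alkyl one. Potassium tert-butoxide is added to trichloroethylene to give (E)-1-tert-butoxy-1,2-dichloroethene F2. n-BuLi (2 equiv, THF, −78 °C) followed by methanol converts F2 into tert-butoxyacetylene F3, which is used fresh because it loses isobutene on warming. The fallback then sets out from 9, which is irradiated with F3 under the conditions of step 6; alkoxyacetylenes are established partners in this benzannulation and are polarised in the same sense. This should give 4'-(benzyloxy)-7-tert-butoxy-5-hydroxyflavone F4. TFA in CH2Cl2 at 0 °C cleaves the aryl tert-butyl ether without touching the benzyl ether, and the route is rejoined at 20.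

Step 8. Sulfation may be incomplete, and much material may be lost when the ionic monoester is separated from pyridinium salts and inorganic sulfate. The fallback carries the sulfate as a neutral diester. It sets out from 20, which is treated with 2,2,2-trichloroethyl chlorosulfate, Et3N and DMAP in THF to give 4'-(benzyloxy)-5-hydroxyflavon-7-yl 2,2,2-trichloroethyl sulfate F5, which can be purified on silica. Pd/C with ammonium formate in MeOH should then remove the trichloroethyl group and the benzyl ether in one operation to give ammonium apigenin 7-sulfate F6. Cold protonation and desalting as in step 9 bring the route back at 23.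

**Further compounds**

F1 | step 6 | ethyl 3-[4-(benzyloxy)phenyl]-3-oxopropanoate | CCOC(=O)CC(=O)c1ccc(OCc2ccccc2)cc1
F2 | step 5 | (E)-1-tert-butoxy-1,2-dichloroethene | CC(C)(C)O/C(Cl)=C\Cl
F3 | step 5 | tert-butoxyacetylene | C#COC(C)(C)C
F4 | step 5 | 4'-(benzyloxy)-7-tert-butoxy-5-hydroxyflavone | O=c1cc(-c2ccc(OCc3ccccc3)cc2)oc2cc(OC(C)(C)C)cc(O)c12
F5 | step 8 | 4'-(benzyloxy)-5-hydroxyflavon-7-yl 2,2,2-trichloroethyl sulfate | O=c1cc(-c2ccc(OCc3ccccc3)cc2)oc2cc(OS(=O)(=O)OCC(Cl)(Cl)Cl)cc(O)c12
F6 | step 8 | ammonium apigenin 7-sulfate | [NH4+].O=c1cc(-c2ccc(O)cc2)oc2cc(OS(=O)(=O)[O-])cc(O)c12
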